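Whatever the reagent does, target and isomer of the product both grow from intermediate, so the ratio of their rates of formation contains no reagent.

- north: substrate 0.25 M; reagent 0.75 M; run made earlier
- flask: substrate 0.25 M; reagent 0.375 M; time 5.0 d

north run (percent of the substrate charged)

| time / h | target / % | isomer of the product / % |
|---|---|---|
| 2.00 | 1.1 | 0.3 |
| 6.00 | 11.3 | 3.7 |
| 12.0 | 22.9 | 11.6 |
| 15.0 | 28.6 | 12.0 |
| 25.0 | 34.1 | 17.9 |

(scatter of a reading: 1 percentage point)

- a species is counted by the substrate in it: one homo dimer counts as two
- the numbers in the tables scatter with a standard deviation of 1 percentage point
- candidate steps: 2 substrate -> homo dimer; intermediate <-> target; substrate + reagent -> intermediate + by-product; reagent -> decomposition product; intermediate <-> isomer of the product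

- share of target in target plus isomer of the product at 4.0 h
- share of target in target plus isomer of the product at 5.0 d

Adding the north readings up to 15.0 h gives the branch share, the target's part of target plus isomer, which I take for the split between the two forward steps, 69.8%, a reading of the selectivity under kinetic control. The flask has half the reagent of the north run, which slows the making of intermediate but enters neither branch, and 4.0 h is shorter than 15.0 h, so I put the early share of the flask at the branch share.

At 25.0 h the north share reads 65.6%, a drift of 4.3 percentage points against a scatter of 1 point per reading. The 5.0 d of the flask holds 4.80 north spans, so a constant drift would end at 49.4%. That constancy is the weak link: a share relaxing towards an equilibrium ratio slows as it nears it. A drift that falls by a factor 2 each span ends at 61.6% instead, and I commit to the mean of the two, 55.5%.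

The forecast gives 73% at 4.0 h and 50% at 5.0 d, between 22% and 70%, saying of the equilibrium ratio: “it isn't determined by these data”.

The flask gives 69.2% at 4.0 h and 54.3% at 5.0 d.

    2 substrate → homo dimer (k = 0.00669 /M/min)
    intermediate ⇌ target (K = 2.50, k = 0.00115 /min)
    substrate + reagent → intermediate + by-product (k = 0.00520 /M/min)
    reagent → decomposition product (k = 3.02 × 10⁻⁶ /min)
    intermediate ⇌ isomer of the product (K = 2.40, k = 5.01 × 10⁻⁴ /min)

The branch share of 69.8% stands beside that first value, and beside the 69.1% at 4.0 h of a neighbour flask charged with 1.0 M of substrate, its other charges unchanged. In the flask the half-life of target for going back through intermediate, 1.0 d, is shorter than the 5.0 d, so 4.78 such half-lives fit. Between 2.50 d and 5.00 d target in the flask goes from 26.6% to 24.7% of the substrate charged, isomer of the product goes from 17.8% to 20.7%, and the share stands at 54.3%.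

(All runs come from a simulation from invented constants; the scatter is artificial.)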